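Remark: flavanone locants are used, unprimed for the chromanone that carries the 4-methoxyphenyl ring (rings A, B, C) and doubly primed for the one that carries the 4-hydroxyphenyl ring. The SMILES reads (2S,3R,2''S,3''R), so both pyranone rings are 2,3-trans and the halves are homochiral. Wherever the ProPhenol ligand is named, the enantiomer that adds the alkynyl group to the Re face of the aryl aldehyde is meant.

## Structural features

The target is a 3,3''-linked biflavanone: two 5,7-dihydroxychroman-4-ones joined by the single bond C3–C3''. One carries a 4-methoxyphenyl ring B at C2 and the other a 4-hydroxyphenyl ring B'' at C2'', so the two halves differ only at one remote oxygen. C2, C3, C3'' and C2'' are four contiguous stereocentres on a pseudo-C2-symmetric core. C3 and C3'' are alpha to ketones and can be corrected by enolisation to the diequatorial 2,3-trans arrangement. C2 and C2'' are benzylic aryl ethers beta to the ketones; their configuration is lost by E1cB ring opening to a 2'-hydroxychalcone or by acid ionisation, so they must be set absolutely and never reopened. Once C2 and C2'' are both S, the only all-trans isomer is the target. Fragile groups are the five free phenols (which need a mask orthogonal to the one methyl ether) and the two beta-aryloxy ketones. The real difficulty is the C3–C3'' bond between two hindered secondary carbons, combined with the need to join two almost identical halves as a heterodimer.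

The feature exploited is that C4(=O)–C3–C3''–C4''(=O) is a 1,4-diketone in which each acyl carbon is tied through C4a–C8a–O1 to C2 (or C2''), and C3 and C3'' each carry one hydrogen. Each ring C is therefore the formal intramolecular hydroacylation adduct of a 2-formylaryl ether, and the C3–C3'' bond can be the two carbons of an alkyne that accepts two acyl–H units. In one sentence: a carbene-catalysed double intramolecular hydroacylation (alkyne hydroacylation, then Stetter) of the bis(2-formylaryl) ether of an unsymmetrical 1,4-diarylbut-2-yne-1,4-diol.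

## Logic of the disconnections

14 to 13: the five O–CH2Ph bonds are cut. Benzyl ethers mask all phenols, are removed under neutral conditions and are orthogonal to the methyl ether that stays. The demand is that the final hydrogenolysis spares the benzylic C2–O1 and C2''–O1'' bonds.

13 to 10 (key): the acyl–carbon bonds C4–C3 and C4''–C3'' are cut and one hydrogen is taken from each of C3 and C3''. The C3–C3'' single bond becomes the triple bond of 10 and both ketones become formyl groups. Both rings C, the stereocentres C3 and C3'' and the hindered central bond disappear. What remains is a linear four-carbon chain with two carbinol-derived stereocentres that is already unsymmetrical. The forward step must generate acyl-anion equivalents from hindered, electron-rich aldehydes, close exo in both cyclisations (through 11 or 12) and be mild enough to leave C2 and C2'' untouched.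

10 to 6 and 9: the two C(sp3)–O(aryl) bonds are cut. The same phenol 9 is used twice, and 6 carries all the stereochemical information. The forward step must be stereospecific at two ionisation-prone carbinol carbons; because it proceeds with inversion, 6 must have the opposite spatial sense at both centres.

9 to 7 and 8: two O–benzyl bonds are cut. The hydroxyl that is hydrogen-bonded to the formyl group is the least reactive and should stay free.

6 to 4 and 5: the C(sp)–C(carbinol) bond on the benzyloxyphenyl side is cut. The two different aryl aldehydes enter one after the other, so the heterodimer problem is settled here by construction. The forward addition must be reagent-controlled and tolerate the free hydroxyl of 4.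

4 to 3 to 1 and 2: the C–Si bond is cut, then the C(sp)–C(carbinol) bond on the methoxyphenyl side. This leaves two commercial materials and one catalytic asymmetric alkynylation.

## Other disconnections considered

Alternative 1: cut C3–C3'' directly (the first idea, and the likely biogenetic one). The forward step is oxidative heterocoupling of the lithium enolates of the protected flavanones A1 and A2 (LiN(SiMe3)2, then CuCl2 or I2) to give 13. Two nearly identical enolates should give a statistical mixture of two homodimers and the heterodimer. The bond must form between two secondary carbons that each sit next to an aryl-bearing stereocentre. Each flavanone enolate is one E1cB step from the ring-opened chalcone phenolate, which erodes C2. A1 and A2 each need their own enantioselective synthesis, so the route is not shorter. The chosen plan never has to form this bond.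

Alternative 2: the same C3–C3'' bond with a temporary silicon tether. The enolates of A1 and A2 are joined stepwise with iPr2SiCl2 to the mixed bis-enol ether A3, which is oxidised with (NH4)2Ce(NO3)6/NaHCO3 in MeCN to close the bond intramolecularly and give 13. The tether removes the statistical problem and favours the homochiral pairing. It still needs two enolisations of ring-opening-prone flavanones, an unsymmetrical silylation sequence, and a one-electron oxidant in the presence of benzyl-protected phloroglucinol rings. It also inherits the two separate asymmetric flavanone syntheses, so it is longer than seven steps.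

Alternative 3: cut both O1–C2 and O1''–C2'' bonds. The diketone A4 is condensed in turn with the two aryl aldehydes to the bis(arylidene) diketone A5, and a double 6-endo oxa-Michael addition closes both rings C. All four stereocentres would have to be set in two reversible conjugate additions. After the first closure the second is under substrate control, with little energetic bias between the homochiral and the meso-type all-trans products. A4 is prone to Paal–Knorr furan formation under condensation conditions, and the two aldehydes must be introduced with mono-selectivity. Stereocontrol is therefore weaker than in the chosen plan, where C2 and C2'' are set by reagent control before any ring exists.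

Key step: step 6

## Steps

Step 1
Reactants: 1 4-methoxybenzaldehyde; 2 ethynyltrimethylsilane
Product: 3 (S)-1-(4-methoxyphenyl)-3-(trimethylsilyl)prop-2-yn-1-ol
Conditions: Me2Zn (3 equiv), ProPhenol ligand (10 mol %), Ph3P=O (20 mol %), toluene, 0 °C
Reagents that add atoms: none
Why: Catalytic asymmetric alkynylation of an aryl aldehyde by a zinc alkynylide under a dinuclear zinc–ProPhenol catalyst; Re-face delivery of the alkynyl group sets the carbinol centre as S (O > alkynyl > aryl).

Step 2
Reactants: 3 (S)-1-(4-methoxyphenyl)-3-(trimethylsilyl)prop-2-yn-1-ol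
Product: 4 (R)-1-(4-methoxyphenyl)prop-2-yn-1-ol
Conditions: K2CO3 (cat.), MeOH, rt
Reagents that add atoms: none
Why: Methanolysis of the C(sp)–Si bond; the stereocentre is not touched, and the descriptor changes from S to R only because a terminal ethynyl group ranks below aryl.

Step 3
Reactants: 4 (R)-1-(4-methoxyphenyl)prop-2-yn-1-ol; 5 4-(benzyloxy)benzaldehyde
Product: 6 (1S,4S)-1-[4-(benzyloxy)phenyl]-4-(4-methoxyphenyl)but-2-yne-1,4-diol
Conditions: Me2Zn (4 equiv), ProPhenol ligand (10 mol %), Ph3P=O (20 mol %), toluene, 0 °C to rt
Reagents that add atoms: none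
Why: Second catalytic asymmetric alkynylation with the same ligand enantiomer, the free hydroxyl being carried as its methylzinc alkoxide; the new centre is set by the catalyst (Re face) because the existing one is remote across the alkyne, and any minor mis-addition should appear as the separable meso-type diastereomer and not as the enantiomer.

Step 4
Reactants: 7 2,4,6-trihydroxybenzaldehyde; 8 benzyl bromide (2.1 equiv)
Product: 9 2,4-bis(benzyloxy)-6-hydroxybenzaldehyde
Conditions: K2CO3, DMF, rt
Reagents that add atoms: none
Why: Williamson etherification; the hydroxyl hydrogen-bonded to the formyl group is the least nucleophilic and should remain free, as is usual for 2-hydroxyaryl carbonyl compounds.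

Step 5
Reactants: 6 (1S,4S)-1-[4-(benzyloxy)phenyl]-4-(4-methoxyphenyl)but-2-yne-1,4-diol; 9 2,4-bis(benzyloxy)-6-hydroxybenzaldehyde (2.4 equiv)
Product: 10 2,2'-{[(1R,4R)-1-[4-(benzyloxy)phenyl]-4-(4-methoxyphenyl)but-2-yne-1,4-diyl]bis(oxy)}bis[4,6-bis(benzyloxy)benzaldehyde]
Conditions: PPh3, DIAD, toluene, −20 to 0 °C
Reagents that add atoms: none
Why: Double Mitsunobu etherification with SN2 inversion at both carbinol carbons, giving the (1R,4R) diether that has the spatial arrangement of C2 and C2'' of the target; the linear alkyne prevents cyclisation of the diol, and the electron-withdrawing alkynyl group with its second oxygen substituent should slow ionisation of the oxyphosphonium intermediates enough for clean inversion in a non-polar solvent at low temperature.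

Step 6
Reactants: 10 2,2'-{[(1R,4R)-1-[4-(benzyloxy)phenyl]-4-(4-methoxyphenyl)but-2-yne-1,4-diyl]bis(oxy)}bis[4,6-bis(benzyloxy)benzaldehyde]
Product: 13 (2S,3R)-5,7-bis(benzyloxy)-3-{(2S,3R)-5,7-bis(benzyloxy)-2-[4-(benzyloxy)phenyl]-4-oxo-3,4-dihydro-2H-chromen-3-yl}-2-(4-methoxyphenyl)-2,3-dihydro-4H-chromen-4-one, via E-alkylidene chromanone closed first on the methoxyphenyl side 11 (not isolated), via E-alkylidene chromanone closed first on the benzyloxyphenyl side 12 (not isolated)
Conditions: 3-mesityl-4,5-dimethylthiazolium perchlorate (20 mol %), K2CO3 (40 mol %), THF, 60 °C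
Reagents that add atoms: none
Why: The carbene adds to one formyl group to give a Breslow intermediate, whose nucleophilic carbon and enol O–H add syn across the alkyne in a concerted Conia-ene-type hydroacylation (6-exo-dig, new C4–C3 or C4''–C3'' bond) that releases the carbene and the E-configured 3-alkylidene chroman-4-one 11 or 12. The second formyl group, now held on the gamma-oxygen of this enone, forms its own Breslow intermediate and closes the second pyranone by intramolecular Stetter addition to the beta-carbon (6-exo-trig), and proton transfer to the enolate gives the 1,4-diketone. The closest known reaction type is the carbene-catalysed hydroacylation of the unactivated alkyne of 2-(propargyloxy)benzaldehydes followed by a Stetter reaction on the alkylidene chromanone so formed, together with the intramolecular Stetter route to 3-substituted chroman-4-ones. The stereocentre made in the Stetter step (C3'' from 11, C3 from 12) is set in a chair-like closure with the neighbouring 2-aryl group pseudo-equatorial, so the new ring should be 2,3-trans. The last stereocentre arises by protonation of the enolate. Both new centres are alpha to a ketone and should also be corrected by enolisation under the weakly basic conditions to the diequatorial arrangement, while C2 and C2'' are not involved; with both fixed in the same sense the all-trans product can only be (2S,3R,2''S,3''R). The step needs exo over 7-endo closure, which the three-atom O–C tether secures; it needs no crossed benzoin, which the doubly ortho-substituted electron-rich aldehydes disfavour; and the hetero pairing is built into the alkyne, so either aldehyde may react first and both orders converge on 13.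

Step 7
Reactants: 13 (2S,3R)-5,7-bis(benzyloxy)-3-{(2S,3R)-5,7-bis(benzyloxy)-2-[4-(benzyloxy)phenyl]-4-oxo-3,4-dihydro-2H-chromen-3-yl}-2-(4-methoxyphenyl)-2,3-dihydro-4H-chromen-4-one
Product: 14 (2S,3R)-5,7-dihydroxy-3-[(2S,3R)-5,7-dihydroxy-2-(4-hydroxyphenyl)-4-oxo-3,4-dihydro-2H-chromen-3-yl]-2-(4-methoxyphenyl)-2,3-dihydro-4H-chromen-4-one
Conditions: H2 (1 atm), Pd/C, EtOAc–MeOH, rt
Reagents that add atoms: none
Why: Hydrogenolysis of the five benzyl ethers under neutral conditions; the methyl ether stays, no stereocentre is touched, and no base or acid is present that could open the pyranone rings.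

## Compound list

1 | 4-methoxybenzaldehyde | COc1ccc(C=O)cc1 | starting material
2 | ethynyltrimethylsilane | C#C[Si](C)(C)C | starting material
3 | (S)-1-(4-methoxyphenyl)-3-(trimethylsilyl)prop-2-yn-1-ol | COc1ccc(cc1)[C@H](O)C#C[Si](C)(C)C | intermediate
4 | (R)-1-(4-methoxyphenyl)prop-2-yn-1-ol | COc1ccc(cc1)[C@H](O)C#C | intermediate
5 | 4-(benzyloxy)benzaldehyde | O=Cc1ccc(OCc2ccccc2)cc1 | starting material
6 | (1S,4S)-1-[4-(benzyloxy)phenyl]-4-(4-methoxyphenyl)but-2-yne-1,4-diol | COc1ccc(cc1)[C@H](O)C#C[C@@H](O)c1ccc(OCc2ccccc2)cc1 | intermediate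
7 | 2,4,6-trihydroxybenzaldehyde | O=Cc1c(O)cc(O)cc1O | starting material
8 | benzyl bromide | BrCc1ccccc1 | starting material
9 | 2,4-bis(benzyloxy)-6-hydroxybenzaldehyde | O=Cc1c(O)cc(OCc2ccccc2)cc1OCc1ccccc1 | intermediate
10 | 2,2'-{[(1R,4R)-1-[4-(benzyloxy)phenyl]-4-(4-methoxyphenyl)but-2-yne-1,4-diyl]bis(oxy)}bis[4,6-bis(benzyloxy)benzaldehyde] | COc1ccc(cc1)[C@H](C#C[C@@H](c1ccc(OCc2ccccc2)cc1)Oc1cc(OCc2ccccc2)cc(OCc2ccccc2)c1C=O)Oc1cc(OCc2ccccc2)cc(OCc2ccccc2)c1C=O | intermediate
11 | (2R,3E)-5,7-bis(benzyloxy)-3-{(2S)-2-[4-(benzyloxy)phenyl]-2-[3,5-bis(benzyloxy)-2-formylphenoxy]ethylidene}-2-(4-methoxyphenyl)-2,3-dihydro-4H-chromen-4-one | COc1ccc(cc1)[C@H]1Oc2cc(OCc3ccccc3)cc(OCc3ccccc3)c2C(=O)/C1=C/[C@@H](c1ccc(OCc2ccccc2)cc1)Oc1cc(OCc2ccccc2)cc(OCc2ccccc2)c1C=O | intermediate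
12 | (2R,3E)-5,7-bis(benzyloxy)-2-[4-(benzyloxy)phenyl]-3-{(2S)-2-[3,5-bis(benzyloxy)-2-formylphenoxy]-2-(4-methoxyphenyl)ethylidene}-2,3-dihydro-4H-chromen-4-one | COc1ccc(cc1)[C@H](/C=C1/C(=O)c2c(OCc3ccccc3)cc(OCc3ccccc3)cc2O[C@@H]1c1ccc(OCc2ccccc2)cc1)Oc1cc(OCc2ccccc2)cc(OCc2ccccc2)c1C=O | intermediate
13 | (2S,3R)-5,7-bis(benzyloxy)-3-{(2S,3R)-5,7-bis(benzyloxy)-2-[4-(benzyloxy)phenyl]-4-oxo-3,4-dihydro-2H-chromen-3-yl}-2-(4-methoxyphenyl)-2,3-dihydro-4H-chromen-4-one | COc1ccc([C@H]2Oc3cc(OCc4ccccc4)cc(OCc4ccccc4)c3C(=O)[C@@H]2[C@H]2C(=O)c3c(OCc4ccccc4)cc(OCc4ccccc4)cc3O[C@@H]2c2ccc(OCc3ccccc3)cc2)cc1 | intermediate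
14 | (2S,3R)-5,7-dihydroxy-3-[(2S,3R)-5,7-dihydroxy-2-(4-hydroxyphenyl)-4-oxo-3,4-dihydro-2H-chromen-3-yl]-2-(4-methoxyphenyl)-2,3-dihydro-4H-chromen-4-one | COc1ccc([C@H]2Oc3cc(O)cc(O)c3C(=O)[C@@H]2[C@H]2C(=O)c3c(O)cc(O)cc3O[C@@H]2c2ccc(O)cc2)cc1 | target

## Step count and least certain steps

Total: 7 steps. Longest linear sequence: 6 steps (1, 2, 3, 5, 6, 7); step 4 is a one-step branch.

Step 6 (key step). Three processes are the most likely to go wrong:
- Carbene addition to the doubly ortho-substituted, electron-rich formyl groups may be slow.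
- The alkylidene intermediate may isomerise under base by gamma-deprotonation at C2 into the aromatic flavone, which destroys a C2 stereocentre.
- The Stetter enolate may open a pyranone ring by E1cB before it is protonated, which would scramble C2 or C2''.

Incomplete equilibration that leaves a 2,3-cis ring would be corrected by brief acid-catalysed enolisation. The fallback replaces acyl-anion chemistry with acyl-radical chemistry under neutral conditions; it sets out from 10 and returns at 13. Pinnick oxidation of both formyl groups (NaClO2, NaH2PO4, 2-methylbut-2-ene, tBuOH–H2O) would give 2,2'-{[(1R,4R)-1-[4-(benzyloxy)phenyl]-4-(4-methoxyphenyl)but-2-yne-1,4-diyl]bis(oxy)}bis[4,6-bis(benzyloxy)benzoic acid] F1. PhSeSePh and Bu3P would convert it into the corresponding Se,Se'-diphenyl bis(carboselenoate) F2. Slow addition of Bu3SnH with AIBN in benzene at 80 °C would then generate the aroyl radicals. One closes 6-exo-dig onto the alkyne and the vinyl radical is reduced. The other adds 6-exo-trig to the beta-carbon of the resulting enone, and hydrogen transfer to the alpha-keto radical gives 13.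

Step 5. The oxyphosphonium intermediates are benzylic, propargylic and para-alkoxy-substituted. Partial ionisation would cause loss of configuration at one carbinol carbon and formation of the meso-type diether, and the hydrogen-bonded phenol may react sluggishly. The fallback forms the aryl ethers by nucleophilic aromatic substitution, which does not touch the C–O bond of the stereocentre. It sets out from 1, 2 and 5 and returns at 10. Steps 1 to 3 run with the antipodal ligand would give (R)-1-(4-methoxyphenyl)-3-(trimethylsilyl)prop-2-yn-1-ol F3, (S)-1-(4-methoxyphenyl)prop-2-yn-1-ol F4 and (1R,4R)-1-[4-(benzyloxy)phenyl]-4-(4-methoxyphenyl)but-2-yne-1,4-diol F5. 1,3,5-Trifluorobenzene with BnOH/NaH would give 1,3-bis(benzyloxy)-5-fluorobenzene F6, and Vilsmeier–Haack formylation (POCl3, DMF) would give 2,4-bis(benzyloxy)-6-fluorobenzaldehyde F7. The disodium alkoxide of F5 (NaH, DMF, 0 °C) would displace fluoride from two equivalents of F7 with retention at carbon to give 10.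

Step 3. The methylzinc alkoxide formed from the free hydroxyl of 4 may aggregate with the dinuclear zinc catalyst and lower turnover or facial selectivity, or engage in hydride transfer to the aldehyde. The fallback masks the hydroxyl; it sets out from 3 and returns at 6. TBSCl/imidazole would give tert-butyl{[(1S)-1-(4-methoxyphenyl)-3-(trimethylsilyl)prop-2-yn-1-yl]oxy}dimethylsilane F8. K2CO3/MeOH would remove only the C-silyl group to give tert-butyl{[(1R)-1-(4-methoxyphenyl)prop-2-yn-1-yl]oxy}dimethylsilane F9. The same alkynylation of 5 would give (1S,4S)-1-[4-(benzyloxy)phenyl]-4-{[tert-butyl(dimethyl)silyl]oxy}-4-(4-methoxyphenyl)but-2-yn-1-ol F10, and Bu4NF in THF would release 6.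

Step 7. Hydrogenolysis of the benzylic C2–O1 or C2''–O1'' bond (opening to a dihydrochalcone) or reduction of an aryl ketone may compete with the removal of five benzyl groups. The fallback cleaves the benzyl ethers by a Lewis acid instead of by hydrogen; it sets out from 13 and returns at 14. BCl3 with pentamethylbenzene as cation scavenger in CH2Cl2 at −78 °C should leave the unchelated methyl ether intact, and the low temperature should prevent ionisation at C2. No new compound is made.

## Further compounds

F1 | step 6 | 2,2'-{[(1R,4R)-1-[4-(benzyloxy)phenyl]-4-(4-methoxyphenyl)but-2-yne-1,4-diyl]bis(oxy)}bis[4,6-bis(benzyloxy)benzoic acid] | COc1ccc(cc1)[C@H](C#C[C@@H](c1ccc(OCc2ccccc2)cc1)Oc1cc(OCc2ccccc2)cc(OCc2ccccc2)c1C(=O)O)Oc1cc(OCc2ccccc2)cc(OCc2ccccc2)c1C(=O)O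
F2 | step 6 | Se,Se'-diphenyl 2,2'-{[(1R,4R)-1-[4-(benzyloxy)phenyl]-4-(4-methoxyphenyl)but-2-yne-1,4-diyl]bis(oxy)}bis[4,6-bis(benzyloxy)benzenecarboselenoate] | COc1ccc(cc1)[C@H](C#C[C@@H](c1ccc(OCc2ccccc2)cc1)Oc1cc(OCc2ccccc2)cc(OCc2ccccc2)c1C(=O)[Se]c1ccccc1)Oc1cc(OCc2ccccc2)cc(OCc2ccccc2)c1C(=O)[Se]c1ccccc1
F3 | step 5 | (R)-1-(4-methoxyphenyl)-3-(trimethylsilyl)prop-2-yn-1-ol | COc1ccc(cc1)[C@@H](O)C#C[Si](C)(C)C
F4 | step 5 | (S)-1-(4-methoxyphenyl)prop-2-yn-1-ol | COc1ccc(cc1)[C@@H](O)C#C
F5 | step 5 | (1R,4R)-1-[4-(benzyloxy)phenyl]-4-(4-methoxyphenyl)but-2-yne-1,4-diol | COc1ccc(cc1)[C@@H](O)C#C[C@H](O)c1ccc(OCc2ccccc2)cc1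
F6 | step 5 | 1,3-bis(benzyloxy)-5-fluorobenzene | Fc1cc(OCc2ccccc2)cc(OCc2ccccc2)c1
F7 | step 5 | 2,4-bis(benzyloxy)-6-fluorobenzaldehyde | O=Cc1c(F)cc(OCc2ccccc2)cc1OCc1ccccc1
F8 | step 3 | tert-butyl{[(1S)-1-(4-methoxyphenyl)-3-(trimethylsilyl)prop-2-yn-1-yl]oxy}dimethylsilane | COc1ccc(cc1)[C@H](O[Si](C)(C)C(C)(C)C)C#C[Si](C)(C)C
F9 | step 3 | tert-butyl{[(1R)-1-(4-methoxyphenyl)prop-2-yn-1-yl]oxy}dimethylsilane | COc1ccc(cc1)[C@H](O[Si](C)(C)C(C)(C)C)C#C
F10 | step 3 | (1S,4S)-1-[4-(benzyloxy)phenyl]-4-{[tert-butyl(dimethyl)silyl]oxy}-4-(4-methoxyphenyl)but-2-yn-1-ol | COc1ccc(cc1)[C@H](O[Si](C)(C)C(C)(C)C)C#C[C@@H](O)c1ccc(OCc2ccccc2)cc1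
F0 | step 7 | none | none
A1 | alternative 1 | (2S)-5,7-bis(benzyloxy)-2-(4-methoxyphenyl)-2,3-dihydro-4H-chromen-4-one | COc1ccc([C@H]2Oc3cc(OCc4ccccc4)cc(OCc4ccccc4)c3C(=O)C2)cc1
A2 | alternative 1 | (2S)-5,7-bis(benzyloxy)-2-[4-(benzyloxy)phenyl]-2,3-dihydro-4H-chromen-4-one | C(Oc1ccc([C@H]2Oc3cc(OCc4ccccc4)cc(OCc4ccccc4)c3C(=O)C2)cc1)c1ccccc1
A3 | alternative 2 | {[(2S)-5,7-bis(benzyloxy)-2-(4-methoxyphenyl)-2H-chromen-4-yl]oxy}{[(2S)-5,7-bis(benzyloxy)-2-[4-(benzyloxy)phenyl]-2H-chromen-4-yl]oxy}di(propan-2-yl)silane | COc1ccc([C@H]2Oc3cc(OCc4ccccc4)cc(OCc4ccccc4)c3C(O[Si](C(C)C)(C(C)C)OC3=C[C@@H](c4ccc(OCc5ccccc5)cc4)Oc4cc(OCc5ccccc5)cc(OCc5ccccc5)c34)=C2)cc1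
A4 | alternative 3 | 1,4-bis[2,4-bis(benzyloxy)-6-hydroxyphenyl]butane-1,4-dione | O=C(CCC(=O)c1c(O)cc(OCc2ccccc2)cc1OCc1ccccc1)c1c(O)cc(OCc2ccccc2)cc1OCc1ccccc1
A5 | alternative 3 | (2E,3E)-2-[4-(benzyloxy)benzylidene]-1,4-bis[2,4-bis(benzyloxy)-6-hydroxyphenyl]-3-(4-methoxybenzylidene)butane-1,4-dione | COc1ccc(/C=C(\C(=C/c2ccc(OCc3ccccc3)cc2)C(=O)c2c(O)cc(OCc3ccccc3)cc2OCc2ccccc2)C(=O)c2c(O)cc(OCc3ccccc3)cc2OCc2ccccc2)cc1
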